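Count the reagent first.

common to all: starting material 20 mM; initiator 1.5 mM

| charge | reagent | protic impurity | remark | time |
|---|---|---|---|---|
| elm | 3.2 mM | 0.40 mM | run made earlier |  |
| larch | 30 mM | 0.40 mM | run made earlier |  |
| Saturday's | 5.00 mM | 0.400 mM |  | 25 min |
| Tuesday's | 10.0 mM | 0.400 mM |  | 25 min |
| Thursday's | 20.0 mM | 0.400 mM |  | 25 min |
| Friday's | 40.0 mM | 0.400 mM |  | 25 min |

| run | time / min | target / % | starting material / % |
|---|---|---|---|
| elm | 0.833 | 13 | 87 |
| elm | 2.50 | 20 | 80 |
| elm | 4.00 | 14 | 79 |
| elm | 6.00 | 13 | 81 |
| elm | 10.0 | 16 | 82 |
| elm | 12.0 | 15 | 84 |
| larch | 1.00 | 63 | 35 |
| larch | 1.50 | 83 | 11 |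
| larch | 3.00 | 89 | 1 |
| larch | 5.00 | 78 | 0 |
| larch | 8.00 | 71 | 1 |
| larch | 12.0 | 59 | 0 |

(readings scatter by 2 percentage points)

- amount of target at the end, in percent of the starting material charged for Saturday's, Tuesday's, Thursday's, Friday's, in this order
- how that number moves from the first to the last of them (falls, then rises / rises, then falls / falls all the way / rises all the way / hardly changes)

- percentages count the starting material that a species holds: one ended chains counts as two
- steps thought possible: initiator -> 2 initiating radical; starting material + initiating radical -> capped initiator + first chain carrier; reagent + first chain carrier -> target + second chain carrier; starting material + second chain carrier -> released group + first chain carrier; 2 first chain carrier -> ended chains; reagent + target -> over-reaction product; starting material + protic impurity -> quenched substrate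
- "hardly changes" means that all values lie within two and a half points (for a concentration: within two and a half percent of the largest)

1. My bench rule treats the reagent as the limiting reagent: one target costs one reagent, so percent target equals c(reagent)/c(starting material). For elm it gives 16.0%, and the last elm reading is 15%. For Saturday's it gives 25.0%, and for Tuesday's 50.0%.

2. The rule stops where that ratio passes one. Thursday's stands at 1.00, larch at 1.50, Friday's at 2.00. In larch the target falls from 89% to 59% between 3.00 min and 12.0 min, with starting material at 1% or less. I read this as reagent + target → over-reaction product.

3. I subtract the protic impurity from the starting material and so reckon on 19.6 mM of target where the reagent suffices, which puts Thursday's at 98.0%. In larch, c(target) then exceeds c(reagent) by a fixed gap of 9.20 mM, since each over-reaction removes one of each. The readings of 17.8 mM and 11.8 mM then give a second-order constant of 0.00948 /mM/min, a rough reading.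

4. For Friday's I reckon 20.4 mM of reagent left beside 19.6 mM of target when the chain has used the starting material. In my reckoning for Friday's the two stand close together, so I take the over-reaction rate as going with the square of c(target), and not as pseudo-first-order. I use the equal-charge half-time, the time in which equal reagent and target fall to half, 5.38 min. Starting the clock at 3.00 min, as in larch, I get 19.3% for Friday's. So my row rises to Thursday's and drops on Friday's.

5. The forecast reads 24%, 45%, 78%, 19%, rises, then falls, holding that “target decays only through excess reagent”; on Thursday's it sits lower than my figure.

6. The flasks give 24.6%, 48.4%, 92.4%, 22.2%: rises, then falls, turning at 20 mM.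

    initiator → 2 initiating radical (k = 3.00 × 10⁻⁴ /s)
    starting material + initiating radical → capped initiator + first chain carrier (k = 18000 /M/s)
    reagent + first chain carrier → target + second chain carrier (k = 50000 /M/s)
    starting material + second chain carrier → released group + first chain carrier (k = 690 /M/s)
    2 first chain carrier → ended chains (k = 1.00 × 10⁶ /M/s)
    reagent + target → over-reaction product (k = 0.110 /M/s)
    starting material + protic impurity → quenched substrate (k = 1.50 /M/s)

Friday's at 25.0 min holds 22.2% target and 76.3% over-reaction product, with 12.7% of its reagent charge left. With the half-time 5.38 min and the same clock, Friday's target at 250 min reckons to 2.09%. The flask holds 1.64% there.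

The data come from a simulation for substances that don't exist; scatter was added.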